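**Plan**
- Retrosynthesis: cut C5–propenyl (Suzuki–Miyaura, Br as placeholder) and trace the C3 methyl back to a C3 ester. Then cut the dihydrofuran ring at C2–C3 (carbene C–H insertion), the ring-A aryl–C(N2) bond (Pd coupling with ethyl diazoacetate) and the O1–CH2 bond (Mitsunobu).
- Forward: both arenes are bought. The MOM-protected syringyl alcohol and 4-bromo-2-iodo-6-methoxyphenol give a benzyl aryl ether, then the aryldiazoacetate. The only non-aromatic ring (O1–C2–C3–C3a–C7a) is closed last, followed by C3 epimerisation, CO2Et → CH3, propenylation and MOM removal.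
- Enabling feature: C2 is a CH flanked by O1 and the electron-rich syringyl ring, so in the open-chain ether its C–H bond is hydridic and lies 1,5 to C3. C3, a ring-A benzylic carbon, is carried as an ester-bearing carbene carbon; the ester tames the carbene, makes C3 epimerisable and is later reduced to the methyl group.
- Stereochemistry: C2 (S) from the chiral dirhodium catalyst, which selects one enantiotopic benzylic hydrogen. C3 (S) from base equilibration of the kinetic cis ester to the trans ester. The E-alkene comes from a stereodefined boronate.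

Key step: step 6

Assumption: the sense of induction of the tert-leucinate catalyst is taken from the closest 2-aryl cases as recalled (S-catalyst leading to the 2R series), so the R-catalyst is specified; if the first run shows the opposite sense, the mirror-image catalyst is used with no other change.

**Route**

Step 1
Reactants: 1 syringaldehyde (4-hydroxy-3,5-dimethoxybenzaldehyde)
Product: 2 3,5-dimethoxy-4-(methoxymethoxy)benzaldehyde
Conditions: MOMCl, iPr2NEt, CH2Cl2, 0 °C to rt
Reagents that add atoms: chloromethyl methyl ether, COCCl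
Why: O-alkylation of the phenoxide gives the MOM acetal, which should survive the base, hydride, Pd and Rh steps and be removable at the end without reduction.

Step 2
Reactants: 2 3,5-dimethoxy-4-(methoxymethoxy)benzaldehyde
Product: 3 [3,5-dimethoxy-4-(methoxymethoxy)phenyl]methanol
Conditions: NaBH4, MeOH, 0 °C
Reagents that add atoms: none
Why: Borohydride reduction of an aryl aldehyde gives the primary benzylic alcohol needed for the etherification, with the acetal untouched.

Step 3
Reactants: 4 4-bromo-2-methoxyphenol
Product: 5 4-bromo-2-iodo-6-methoxyphenol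
Conditions: NIS, TsOH (cat.), MeCN, rt
Reagents that add atoms: N-iodosuccinimide, O=C1CCC(=O)N1I
Why: Electrophilic aromatic iodination is directed by the hydroxyl group to its only free ortho position (para is blocked by Br), which becomes C3a.

Step 4
Reactants: 5 4-bromo-2-iodo-6-methoxyphenol; 3 [3,5-dimethoxy-4-(methoxymethoxy)phenyl]methanol
Product: 6 5-bromo-1-iodo-3-methoxy-2-{[3,5-dimethoxy-4-(methoxymethoxy)phenyl]methoxy}benzene
Conditions: PPh3, DIAD, THF, 0 °C to rt
Reagents that add atoms: none
Why: Mitsunobu etherification of an acidic halophenol with a primary benzylic alcohol forms the O1–C2 bond and avoids the labile electron-rich benzyl halide.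

Step 5
Reactants: 6 5-bromo-1-iodo-3-methoxy-2-{[3,5-dimethoxy-4-(methoxymethoxy)phenyl]methoxy}benzene; 7 ethyl diazoacetate
Product: 8 ethyl 2-(5-bromo-3-methoxy-2-{[3,5-dimethoxy-4-(methoxymethoxy)phenyl]methoxy}phenyl)-2-diazoacetate
Conditions: Pd(PPh3)4 (5 mol %), Ag2CO3 (0.5 equiv), Et3N, toluene, rt, dark
Reagents that add atoms: none
Why: Pd(0)-catalysed cross-coupling of an aryl iodide with the C–H bond of an acceptor diazo compound should proceed at the C–I bond (far faster than C–Br at rt) with the diazo group retained, giving the aryldiazoacetate in one step.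

Step 6
Reactants: 8 ethyl 2-(5-bromo-3-methoxy-2-{[3,5-dimethoxy-4-(methoxymethoxy)phenyl]methoxy}phenyl)-2-diazoacetate
Product: 9 ethyl (2S,3R)-5-bromo-2-[3,5-dimethoxy-4-(methoxymethoxy)phenyl]-7-methoxy-2,3-dihydro-1-benzofuran-3-carboxylate (cis)
Conditions: slow addition of 8 to Rh2(R-PTTL)4 (1 mol %), toluene, −78 °C
Reagents that add atoms: none
Why: Rh(II) extrudes N2 from 8 to give an electrophilic donor/acceptor rhodium carbenoid at the future C3, which inserts into the benzylic ether C–H bond (future C2) through a concerted, asynchronous, hydride-transfer-like three-centre transition state and releases the catalyst. The closest known reaction type is the Rh(II)-carboxylate-catalysed enantioselective intramolecular C–H insertion of ortho-benzyloxy aryldiazoacetates to cis-2-aryl-2,3-dihydrobenzofuran-3-carboxylates. The dihydrofuran ring is closed by 1,5-C–H insertion, i.e. C2–C3 bond formation through a five-membered transition state with O1–C2, C3–C3a and C3a–C7a already in place. C2 is controlled by the catalyst, whose pocket of four N-phthaloyl-tert-leucinate ligands selects one of the two enantiotopic benzylic hydrogens; C3 is formed cis to the aryl group under kinetic control and is reset in step 7, so only C2 has to be fixed here. The step needs chemoselectivity for this insertion over carbene dimerisation or azine formation, attack on the syringyl ring and reaction at OCH3 or OCH2O hydrogens. This should be secured by the activation of the C2–H bond by O1 and the para-alkoxyaryl ring, its 1,5-relationship to the carbene, low temperature with slow addition, and the discriminating donor/acceptor carbenoid, while the aryl bromide and the MOM group are inert.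

Step 7
Reactants: 9 ethyl (2S,3R)-5-bromo-2-[3,5-dimethoxy-4-(methoxymethoxy)phenyl]-7-methoxy-2,3-dihydro-1-benzofuran-3-carboxylate
Product: 10 ethyl (2S,3S)-5-bromo-2-[3,5-dimethoxy-4-(methoxymethoxy)phenyl]-7-methoxy-2,3-dihydro-1-benzofuran-3-carboxylate (trans)
Conditions: NaOEt (0.3 equiv), EtOH/THF, rt
Reagents that add atoms: none
Why: Enolisation and reprotonation α to the ester should equilibrate C3 to the more stable trans arrangement, while C2 has no acidic hydrogen and β-elimination of O1 is stereoelectronically disfavoured (the C2–O1 bond lies in the nodal plane of the enolate), so the catalyst-set centre is kept.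

Step 8
Reactants: 10 ethyl (2S,3S)-5-bromo-2-[3,5-dimethoxy-4-(methoxymethoxy)phenyl]-7-methoxy-2,3-dihydro-1-benzofuran-3-carboxylate
Product: 11 {(2S,3R)-5-bromo-2-[3,5-dimethoxy-4-(methoxymethoxy)phenyl]-7-methoxy-2,3-dihydro-1-benzofuran-3-yl}methanol
Conditions: LiAlH4, THF, 0 °C
Reagents that add atoms: none
Why: Hydride reduction of the ester to the primary alcohol at 0 °C should leave the aryl bromide and the acetal intact and removes the acidity at C3, so the trans relationship is locked (the descriptor at C3 changes only through CIP priorities).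

Step 9
Reactants: 11 {(2S,3R)-5-bromo-2-[3,5-dimethoxy-4-(methoxymethoxy)phenyl]-7-methoxy-2,3-dihydro-1-benzofuran-3-yl}methanol
Product: 13 (2S,3S)-5-bromo-2-[3,5-dimethoxy-4-(methoxymethoxy)phenyl]-7-methoxy-3-methyl-2,3-dihydro-1-benzofuran, via the C3 methanesulfonate 12 (not isolated)
Conditions: MsCl, Et3N, THF, 0 °C; then LiEt3BH (4 equiv), 0 °C to rt
Reagents that add atoms: methanesulfonyl chloride, CS(=O)(=O)Cl (atoms retained in 12 only)
Why: Activation of the primary alcohol as its mesylate followed by SN2 displacement with the strongly nucleophilic, weakly basic triethylborohydride is a standard deoxygenation that touches neither stereocentre nor the aryl bromide.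

Step 10
Reactants: 13 (2S,3S)-5-bromo-2-[3,5-dimethoxy-4-(methoxymethoxy)phenyl]-7-methoxy-3-methyl-2,3-dihydro-1-benzofuran; 14 (E)-prop-1-enylboronic acid pinacol ester
Product: 15 (2S,3S)-2-[3,5-dimethoxy-4-(methoxymethoxy)phenyl]-7-methoxy-3-methyl-5-[(E)-prop-1-enyl]-2,3-dihydro-1-benzofuran
Conditions: Pd(OAc)2 (2 mol %), SPhos (4 mol %), K3PO4, toluene/H2O, 80 °C
Reagents that add atoms: none
Why: Suzuki–Miyaura coupling of the electron-rich aryl bromide with an alkenylboronate proceeds with retention of alkene geometry, and with the phenol still protected no base-induced quinone-methide opening at C2 is possible.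

Step 11
Reactants: 15 (2S,3S)-2-[3,5-dimethoxy-4-(methoxymethoxy)phenyl]-7-methoxy-3-methyl-5-[(E)-prop-1-enyl]-2,3-dihydro-1-benzofuran
Product: 16 odoratisol A, 4-{(2S,3S)-7-methoxy-3-methyl-5-[(E)-prop-1-enyl]-2,3-dihydro-1-benzofuran-2-yl}-2,6-dimethoxyphenol
Conditions: HCl (1.25 M in MeOH), THF, 0 °C to rt, monitored and quenched with NaHCO3
Reagents that add atoms: none
Why: Acid-catalysed cleavage of the aryl MOM acetal should be much faster than protonation of the E-propenyl group or ionisation of the C2–O1 bond in dilute acid, and any reversible ionisation at C2 would return the thermodynamically preferred trans isomer without touching C3.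

**Compound list**
1 | syringaldehyde (4-hydroxy-3,5-dimethoxybenzaldehyde) | COc1cc(C=O)cc(OC)c1O | starting material
2 | 3,5-dimethoxy-4-(methoxymethoxy)benzaldehyde | COCOc1c(OC)cc(C=O)cc1OC | intermediate
3 | [3,5-dimethoxy-4-(methoxymethoxy)phenyl]methanol | COCOc1c(OC)cc(CO)cc1OC | intermediate
4 | 4-bromo-2-methoxyphenol | COc1cc(Br)ccc1O | starting material
5 | 4-bromo-2-iodo-6-methoxyphenol | COc1cc(Br)cc(I)c1O | intermediate
6 | 5-bromo-1-iodo-3-methoxy-2-{[3,5-dimethoxy-4-(methoxymethoxy)phenyl]methoxy}benzene | COc1cc(Br)cc(I)c1OCc1cc(OC)c(OCOC)c(OC)c1 | intermediate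
7 | ethyl diazoacetate | CCOC(=O)C=[N+]=[N-] | starting material
8 | ethyl 2-(5-bromo-3-methoxy-2-{[3,5-dimethoxy-4-(methoxymethoxy)phenyl]methoxy}phenyl)-2-diazoacetate | CCOC(=O)C(=[N+]=[N-])c1cc(Br)cc(OC)c1OCc1cc(OC)c(OCOC)c(OC)c1 | intermediate
9 | ethyl (2S,3R)-5-bromo-2-[3,5-dimethoxy-4-(methoxymethoxy)phenyl]-7-methoxy-2,3-dihydro-1-benzofuran-3-carboxylate (cis) | Brc1cc(OC)c2c(c1)[C@@H](C(=O)OCC)[C@@H](c1cc(OC)c(OCOC)c(OC)c1)O2 | intermediate
10 | ethyl (2S,3S)-5-bromo-2-[3,5-dimethoxy-4-(methoxymethoxy)phenyl]-7-methoxy-2,3-dihydro-1-benzofuran-3-carboxylate (trans) | Brc1cc(OC)c2c(c1)[C@H](C(=O)OCC)[C@@H](c1cc(OC)c(OCOC)c(OC)c1)O2 | intermediate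
11 | {(2S,3R)-5-bromo-2-[3,5-dimethoxy-4-(methoxymethoxy)phenyl]-7-methoxy-2,3-dihydro-1-benzofuran-3-yl}methanol | Brc1cc(OC)c2c(c1)[C@H](CO)[C@@H](c1cc(OC)c(OCOC)c(OC)c1)O2 | intermediate
12 | {(2S,3R)-5-bromo-2-[3,5-dimethoxy-4-(methoxymethoxy)phenyl]-7-methoxy-2,3-dihydro-1-benzofuran-3-yl}methyl methanesulfonate (not isolated) | Brc1cc(OC)c2c(c1)[C@H](COS(C)(=O)=O)[C@@H](c1cc(OC)c(OCOC)c(OC)c1)O2 | intermediate
13 | (2S,3S)-5-bromo-2-[3,5-dimethoxy-4-(methoxymethoxy)phenyl]-7-methoxy-3-methyl-2,3-dihydro-1-benzofuran | Brc1cc(OC)c2c(c1)[C@H](C)[C@@H](c1cc(OC)c(OCOC)c(OC)c1)O2 | intermediate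
14 | (E)-prop-1-enylboronic acid pinacol ester | C/C=C/B1OC(C)(C)C(C)(C)O1 | starting material
15 | (2S,3S)-2-[3,5-dimethoxy-4-(methoxymethoxy)phenyl]-7-methoxy-3-methyl-5-[(E)-prop-1-enyl]-2,3-dihydro-1-benzofuran | C/C=C/c1cc(OC)c2c(c1)[C@H](C)[C@@H](c1cc(OC)c(OCOC)c(OC)c1)O2 | intermediate
16 | odoratisol A, 4-{(2S,3S)-7-methoxy-3-methyl-5-[(E)-prop-1-enyl]-2,3-dihydro-1-benzofuran-2-yl}-2,6-dimethoxyphenol | C/C=C/c1cc(OC)c2c(c1)[C@H](C)[C@@H](c1cc(OC)c(O)c(OC)c1)O2 | target

**Step count**
Total: 11 steps. Longest linear sequence: 10 steps (1 → 2 → 3 → 6 → 8 → 9 → 10 → 11 → 13 → 15 → 16).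

**Steps most likely to fail**

1. Step 6. The catalyst may discriminate poorly between the two enantiotopic benzylic hydrogens, because the 7-methoxy group next to the ether oxygen twists the benzyloxy arm out of the ring plane. Fallback with resolution in place of asymmetric catalysis, setting out from 8: insertion with an achiral catalyst (Rh2(esp)2, CH2Cl2, 0 °C) should give the racemic cis ethyl ester F1. Treatment with NaOEt/EtOH and then aqueous LiOH should epimerise and hydrolyse it to the racemic trans carboxylic acid F2. Crystallisation of its salt with 1-phenylethylamine (whichever antipode gives the less soluble salt of the wanted acid) and liberation with citric acid should give the (2S,3S)-carboxylic acid F3. Reduction with BH3·THF returns to the route at 11.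

2. Step 5. Oxidative addition and transmetalation at the ortho-alkoxy iodide may be slow, and the diazo product may lose N2 on Pd or Ag and end in carbene dimers. Fallback that builds the C–C bond first and installs the diazo group afterwards, setting out from 6: Pd-catalysed coupling with the Reformatsky reagent made from ethyl bromoacetate and zinc (Pd(PPh3)4, THF/DMPU, 45 °C, selective for C–I) should give the ethyl arylacetate F4. Regitz diazo transfer (p-acetamidobenzenesulfonyl azide, DBU, MeCN, 0 °C to rt) returns to the route at 8.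

3. Step 9. The hydride may act as a base and eliminate the mesylate to the exocyclic alkene, which would isomerise to the aromatic benzofuran, or it may attack sulfur and return the alcohol. Fallback through a carbonyl-to-methyl reduction, setting out from 11: Dess–Martin oxidation should give the (2S,3S)-3-carbaldehyde F5, in which the trans arrangement is also the thermodynamic one. Condensation with tosylhydrazide (EtOH, rt) should give the tosylhydrazone F6. Reduction with catecholborane (CHCl3, 0 °C) and then NaOAc·3H2O at reflux should extrude sulfinate and N2 and return to the route at 13.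

**Further compounds**
F1 | step 6 | racemic cis ethyl 5-bromo-2-[3,5-dimethoxy-4-(methoxymethoxy)phenyl]-7-methoxy-2,3-dihydro-1-benzofuran-3-carboxylate (both enantiomers written) | Brc1cc(OC)c2c(c1)[C@@H](C(=O)OCC)[C@@H](c1cc(OC)c(OCOC)c(OC)c1)O2.Brc1cc(OC)c2c(c1)[C@H](C(=O)OCC)[C@H](c1cc(OC)c(OCOC)c(OC)c1)O2
F2 | step 6 | racemic trans 5-bromo-2-[3,5-dimethoxy-4-(methoxymethoxy)phenyl]-7-methoxy-2,3-dihydro-1-benzofuran-3-carboxylic acid (both enantiomers written) | Brc1cc(OC)c2c(c1)[C@H](C(=O)O)[C@@H](c1cc(OC)c(OCOC)c(OC)c1)O2.Brc1cc(OC)c2c(c1)[C@@H](C(=O)O)[C@H](c1cc(OC)c(OCOC)c(OC)c1)O2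
F3 | step 6 | (2S,3S)-5-bromo-2-[3,5-dimethoxy-4-(methoxymethoxy)phenyl]-7-methoxy-2,3-dihydro-1-benzofuran-3-carboxylic acid | Brc1cc(OC)c2c(c1)[C@H](C(=O)O)[C@@H](c1cc(OC)c(OCOC)c(OC)c1)O2
F4 | step 5 | ethyl 2-(5-bromo-3-methoxy-2-{[3,5-dimethoxy-4-(methoxymethoxy)phenyl]methoxy}phenyl)acetate | CCOC(=O)Cc1cc(Br)cc(OC)c1OCc1cc(OC)c(OCOC)c(OC)c1
F5 | step 9 | (2S,3S)-5-bromo-2-[3,5-dimethoxy-4-(methoxymethoxy)phenyl]-7-methoxy-2,3-dihydro-1-benzofuran-3-carbaldehyde | Brc1cc(OC)c2c(c1)[C@H](C=O)[C@@H](c1cc(OC)c(OCOC)c(OC)c1)O2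
F6 | step 9 | N'-[(E)-{(2S,3R)-5-bromo-2-[3,5-dimethoxy-4-(methoxymethoxy)phenyl]-7-methoxy-2,3-dihydro-1-benzofuran-3-yl}methylidene]-4-methylbenzenesulfonohydrazide | Brc1cc(OC)c2c(c1)[C@H](/C=N/NS(=O)(=O)c1ccc(C)cc1)[C@@H](c1cc(OC)c(OCOC)c(OC)c1)O2
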